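The vessel is a stirred flask of constant volume, in which partner adds first to substrate and then, step by step, to what that makes. Each of the four steps that use partner is first order in it, and the crystal step has no partner in its rate.

| setting | ash | maple | cedar |
|---|---|---|---|
| substrate | 0.020 M (fed, over 12 min) | 0.020 M | 0.020 M |
| partner | 1.30 equiv | 1.30 equiv (fed, over 12 min) | 1.30 equiv |
| time | 30 min | 30 min | 30 min |
| remark | all else is in the flask from the start; the feed brings no volume worth counting | all else is in the flask from the start; the feed brings no volume worth counting | everything together at the start |

* which flask leads in amount of bis adduct, in percent of the substrate charged ("all alike" within 1.5 percentage points) (ash / maple / cedar / all alike)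
* how much bis adduct is there at the end, in percent of the substrate charged: ash
* how much bis adduct is there at the end, in percent of the substrate charged: maple
* how much bis adduct is there at the end, in percent of the substrate charged: cedar

Define the clock θ as the time integral of partner concentration. On θ, partner cancels, so as long as no crystals form, cedar and maple follow one path in a, the fraction of substrate left, however partner arrives. Let κ be the constants removing first product, 3.2 L mol⁻¹ min⁻¹ and 0.98 L mol⁻¹ min⁻¹, summed and divided by substrate's 7.0 L mol⁻¹ min⁻¹: 0.597. I found that first product m peaks at a* = 27.8%, where m* = a*/κ = 46.6%. That is 9.31 mM, less than the solubility 19 mM, so I reckoned without crystals.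

Bis adduct peaks where making equals loss, at r·m, with r = 0.229, the selectivity factor. My upper bound was therefore the ceiling C, r times m*, or 10.6%.

Integrating the path to a* gave my floor, 8.63%. Reaching a* needs a mean partner of 6.09 mM over 30 min, about a quarter of the charge, which I judged cedar and maple would manage. In ash, late substrate reads a shorter clock, so I placed ash lower, perhaps under the floor.

The forecast said all alike, placing maple and cedar inside my bracket, since “both end close to the bis adduct's flat maximum”, and ash higher than I did.

| Flask | Forecast | Simulation |
|---|---|---|
| ash | 9% | 8.39% |
| maple | 9.1% | 9.16% |
| cedar | 9.3% | 9.34% |

The simulation gave all alike. Ash ended below my floor, and maple and cedar ended inside the bracket.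

    substrate + partner → first product (k1 = 7.0 L mol⁻¹ min⁻¹)
    partner + first product → bis adduct (k2 = 3.2 L mol⁻¹ min⁻¹)
    partner + bis adduct → triple product (k3 = 14 L mol⁻¹ min⁻¹)
    crystals ⇌ first product, rate k4*(cs4 - [first product]) while solid is left; crystals form when [first product] > cs4 (cs4 = 19 mM, k4 = 3.2 min⁻¹)
    partner + first product → over-reaction product (k5 = 0.98 L mol⁻¹ min⁻¹)

In cedar as charged, bis adduct had a half-life of 1.9 min by its onward step, shorter than the 8.3 min of first product by the step making it, and their quotient is r. Cedar ended at 0.203 bis adduct per first product, and the neighbour with maple's recipe at 0.034 M substrate ended below C, at 9.44%.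

The rate constants stand for no real mixture; the flask was simulated.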